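**Retrosynthetic overview**
1. Target 16 ⇐ protected chalcone 15 by acid removal of three MOM groups.
2. 15 ⇐ alcohol 9 + cinnamoyl Weinreb amide 12 (aryl–C(=O) bond by ortho-lithiation of 9; 12 from aldehyde 10 and ylide 11 by Wittig).
3. 9 ⇐ enone 8 by oxazaborolidine-catalysed reduction, which sets the single (R) carbinol centre.
4. 8 ⇐ arene 2 + enone 3 (key ArC–CH2 bond): the ring carbon of 2, as a diarylzinc, attacks the α-carbon of 3 after that carbon is made electrophilic as an O-bound trivalent-iodine enolate (enolonium).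
5. 2 ⇐ 5-methoxyresorcinol 1; no ring is formed, both benzene rings are bought in 1 and 10.

Assumption: the carbinol centre in the SMILES is read as (R), and 10 and 11 are bought as catalogue compounds.

**Step 1**
Reactants: 1 5-methoxybenzene-1,3-diol (5-methoxyresorcinol)
Product: 2 1-methoxy-3,5-bis(methoxymethoxy)benzene
Conditions: MOMCl (2.5 equiv), K2CO3 (3 equiv), acetone, 0 °C → rt
Reagents that add atoms: chloromethyl methyl ether, COCCl
Why: Williamson-type O-alkylation of both phenoxides by the α-chloro ether; the MOM groups protect the phenols and later direct both ring lithiations.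

**Step 2**
Reactants: 2 1-methoxy-3,5-bis(methoxymethoxy)benzene; 3 3-methylbut-3-en-2-one
Product: 8 1-[4-methoxy-2,6-bis(methoxymethoxy)phenyl]-3-methylbut-3-en-2-one, via aryllithium 4 (not isolated), via diarylzinc 5 (not isolated), via lithium dienolate 6 (not isolated), via enolonium iodane 7 (not isolated)
Conditions: (a) 2, n-BuLi, THF, 0 °C, 1 h; ZnCl2 (0.5 equiv), 0 °C; (b) 3 (1.5 equiv), LiN(SiMe3)2, THF, −78 °C; PhI(OH)OTs, −78 °C, 10 min; (c) a into b, −78 °C → rt; H2O
Reagents that add atoms: none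
Why: Proposed new method: lithium dienolate 6 displaces tosylate on PhI(OH)OTs to give the O-bound trivalent-iodine enolate 7, whose terminal CH2 is now electrophilic (an enolonium), and an aryl group of diarylzinc 5 attacks that carbon in an SN2'-type step with loss of iodobenzene, so two natively nucleophilic carbons (an electron-rich arene carbon and a ketone α-carbon) are joined; the closest known reaction type is the oxidative umpolung α-alkylation of lithium enolates with PhI(OH)OTs and dialkylzincs (and α-arylation of enolonium species by electron-rich arenes), extended here to a diarylzinc and a cross-conjugated dienolate, with the ring position fixed by directed ortho-lithiation between the two OMOM groups (the stronger directors).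

**Step 3**
Reactants: 8 1-[4-methoxy-2,6-bis(methoxymethoxy)phenyl]-3-methylbut-3-en-2-one
Product: 9 (2R)-1-[4-methoxy-2,6-bis(methoxymethoxy)phenyl]-3-methylbut-3-en-2-ol
Conditions: (S)-methyl CBS oxazaborolidine [(S)-1-methyl-3,3-diphenyltetrahydro-1H,3H-pyrrolo[1,2-c][1,3,2]oxazaborole] (0.2 equiv), catecholborane (1.5 equiv), toluene, −78 °C; then MeOH, H2O
Reagents that add atoms: none
Why: Corey–Bakshi–Shibata reduction; the isopropenyl group acts as the large substituent and the benzylic CH2 as the small one, so hydride is delivered in the same sense as acetophenone → (R)-1-phenylethanol with this catalyst, giving the (R)-carbinol by 1,2-reduction without touching the alkene.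

**Step 4**
Reactants: 10 4-(methoxymethoxy)benzaldehyde; 11 N-methoxy-N-methyl-2-(triphenyl-λ5-phosphanylidene)acetamide
Product: 12 (2E)-N-methoxy-3-[4-(methoxymethoxy)phenyl]-N-methylprop-2-enamide
Conditions: toluene, 90 °C
Reagents that add atoms: none
Why: Wittig olefination with an amide-stabilised ylide, which gives the E-alkene under thermodynamic control.

**Step 5**
Reactants: 9 (2R)-1-[4-methoxy-2,6-bis(methoxymethoxy)phenyl]-3-methylbut-3-en-2-ol; 12 (2E)-N-methoxy-3-[4-(methoxymethoxy)phenyl]-N-methylprop-2-enamide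
Product: 15 (2E)-1-{3-[(2R)-2-hydroxy-3-methylbut-3-en-1-yl]-6-methoxy-2,4-bis(methoxymethoxy)phenyl}-3-[4-(methoxymethoxy)phenyl]prop-2-en-1-one, via dilithio species 13 (not isolated), via Weinreb adduct 14 (not isolated)
Conditions: n-BuLi (2.3 equiv), THF, 0 °C, 2 h; 12 (1.3 equiv), −78 → 0 °C; H2O
Reagents that add atoms: none
Why: Directed ortho-metalation then Weinreb ketone synthesis: after the alkoxide forms, the second n-BuLi lithiates one of the two equivalent ring C–H positions flanked by OMOM and OMe, the aryllithium adds 1,2 to amide 12, and the chelated adduct 14 releases the enone only on work-up, so neither over-addition nor conjugate addition occurs; the carbinol centre is untouched.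

**Step 6**
Reactants: 15 (2E)-1-{3-[(2R)-2-hydroxy-3-methylbut-3-en-1-yl]-6-methoxy-2,4-bis(methoxymethoxy)phenyl}-3-[4-(methoxymethoxy)phenyl]prop-2-en-1-one
Product: 16 (2E)-1-{2,4-dihydroxy-3-[(2R)-2-hydroxy-3-methylbut-3-en-1-yl]-6-methoxyphenyl}-3-(4-hydroxyphenyl)prop-2-en-1-one (target)
Conditions: 3 M aq. HCl, MeOH, rt
Reagents that add atoms: none
Why: Acid-catalysed transacetalisation of the three aryl MOM ethers to methanol; at room temperature the E-enone, the methyl ether and the secondary allylic alcohol survive, and a short reaction time limits chalcone-to-flavanone cyclisation.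

**Compound list**
1 | 5-methoxybenzene-1,3-diol (5-methoxyresorcinol) | COc1cc(O)cc(O)c1 | starting material
2 | 1-methoxy-3,5-bis(methoxymethoxy)benzene | COCOc1cc(OC)cc(OCOC)c1 | intermediate
3 | 3-methylbut-3-en-2-one | CC(=O)C(C)=C | starting material
4 | [4-methoxy-2,6-bis(methoxymethoxy)phenyl]lithium | [Li]c1c(OCOC)cc(OC)cc1OCOC | intermediate
5 | bis[4-methoxy-2,6-bis(methoxymethoxy)phenyl]zinc | COCOc1cc(OC)cc(OCOC)c1[Zn]c1c(OCOC)cc(OC)cc1OCOC | intermediate
6 | lithium 3-methylbuta-1,3-dien-2-olate | [Li]OC(=C)C(C)=C | intermediate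
7 | hydroxy[(3-methylbuta-1,3-dien-2-yl)oxy]phenyl-λ3-iodane | C=C(C)C(=C)OI(O)c1ccccc1 | intermediate
8 | 1-[4-methoxy-2,6-bis(methoxymethoxy)phenyl]-3-methylbut-3-en-2-one | C=C(C)C(=O)Cc1c(OCOC)cc(OC)cc1OCOC | intermediate
9 | (2R)-1-[4-methoxy-2,6-bis(methoxymethoxy)phenyl]-3-methylbut-3-en-2-ol | C=C(C)[C@H](O)Cc1c(OCOC)cc(OC)cc1OCOC | intermediate
10 | 4-(methoxymethoxy)benzaldehyde | COCOc1ccc(C=O)cc1 | starting material
11 | N-methoxy-N-methyl-2-(triphenyl-λ5-phosphanylidene)acetamide | CON(C)C(=O)C=P(c1ccccc1)(c1ccccc1)c1ccccc1 | starting material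
12 | (2E)-N-methoxy-3-[4-(methoxymethoxy)phenyl]-N-methylprop-2-enamide | CON(C)C(=O)/C=C/c1ccc(OCOC)cc1 | intermediate
13 | lithium (2R)-1-[3-lithio-4-methoxy-2,6-bis(methoxymethoxy)phenyl]-3-methylbut-3-en-2-olate | C=C(C)[C@H](O[Li])Cc1c(OCOC)cc(OC)c([Li])c1OCOC | intermediate
14 | lithium (2R)-1-{3-[(2E)-1-(lithiooxy)-1-[methoxy(methyl)amino]-3-[4-(methoxymethoxy)phenyl]prop-2-en-1-yl]-4-methoxy-2,6-bis(methoxymethoxy)phenyl}-3-methylbut-3-en-2-olate (epimers at the hemiaminal carbon) | C=C(C)[C@H](O[Li])Cc1c(OCOC)cc(OC)c(C(O[Li])(N(C)OC)/C=C/c2ccc(OCOC)cc2)c1OCOC | intermediate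
15 | (2E)-1-{3-[(2R)-2-hydroxy-3-methylbut-3-en-1-yl]-6-methoxy-2,4-bis(methoxymethoxy)phenyl}-3-[4-(methoxymethoxy)phenyl]prop-2-en-1-one | C=C(C)[C@H](O)Cc1c(OCOC)cc(OC)c(C(=O)/C=C/c2ccc(OCOC)cc2)c1OCOC | intermediate
16 | (2E)-1-{2,4-dihydroxy-3-[(2R)-2-hydroxy-3-methylbut-3-en-1-yl]-6-methoxyphenyl}-3-(4-hydroxyphenyl)prop-2-en-1-one | C=C(C)[C@H](O)Cc1c(O)cc(OC)c(C(=O)/C=C/c2ccc(O)cc2)c1O | target

**Step count**
Total steps: 6. Longest linear sequence: 5 (steps 1, 2, 3, 5, 6).

**Three steps most likely to fail**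

Step 2 (aryl transfer to the enolonium). The zinc reagent may attack iodine instead of carbon (ligand exchange, diaryliodonium formation), or the dienolate-derived iodane may decompose. The fallback sets out from 2 and comes back at 8. It keeps the same bond but uses a shelf-stable α-halo amide and nickel catalysis. Diarylzinc 5, made from 2 as in step 2, is cross-coupled (Ni(acac)2, PPh3, THF, rt) with commercial 2-bromo-N-methoxy-N-methylacetamide to give 2-[4-methoxy-2,6-bis(methoxymethoxy)phenyl]-N-methoxy-N-methylacetamide F1. Isopropenylmagnesium bromide (THF, 0 °C) adds once to give bromomagnesium 2-[methoxy(methyl)amino]-1-[4-methoxy-2,6-bis(methoxymethoxy)phenyl]-3-methylbut-3-en-2-olate F2, which collapses on aqueous work-up to 8.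

Step 3 (enantioselectivity). The bulky benzylic group may erode the size difference that the catalyst reads. The fallback sets out from 8 and comes back at 9. Luche reduction (NaBH4, CeCl3·7H2O, MeOH, −40 °C) gives rac-1-[4-methoxy-2,6-bis(methoxymethoxy)phenyl]-3-methylbut-3-en-2-ol F3. Sharpless kinetic resolution (Ti(O-i-Pr)4, L-(+)-diisopropyl tartrate, t-BuOOH 0.6 equiv, 4 Å sieves, CH2Cl2, −20 °C) epoxidises the (S)-enantiomer to (1S)-2-[4-methoxy-2,6-bis(methoxymethoxy)phenyl]-1-[(2R)-2-methyloxiran-2-yl]ethan-1-ol F4, which is removed by chromatography, and leaves 9 (at most half of the material).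

Step 5 (acylation of the dianion). The hindered aryllithium may add 1,4 to the cinnamoyl amide or deprotonate it. The fallback sets out from 9 and comes back at 15. It builds the enone by aldol condensation instead of acyl substitution. Dianion 13, made from 9 as in step 5, is treated with N-methoxy-N-methylacetamide to give lithium (2R)-1-{3-[1-(lithiooxy)-1-[methoxy(methyl)amino]ethyl]-4-methoxy-2,6-bis(methoxymethoxy)phenyl}-3-methylbut-3-en-2-olate F5. Aqueous work-up gives 1-{3-[(2R)-2-hydroxy-3-methylbut-3-en-1-yl]-6-methoxy-2,4-bis(methoxymethoxy)phenyl}ethan-1-one F6. Claisen–Schmidt condensation of F6 with aldehyde 10 (KOH, MeOH, rt) gives 15.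

**Further compounds**
F1 | step 2 | 2-[4-methoxy-2,6-bis(methoxymethoxy)phenyl]-N-methoxy-N-methylacetamide | CON(C)C(=O)Cc1c(OCOC)cc(OC)cc1OCOC
F2 | step 2 | bromomagnesium 2-[methoxy(methyl)amino]-1-[4-methoxy-2,6-bis(methoxymethoxy)phenyl]-3-methylbut-3-en-2-olate | C=C(C)C(O[Mg]Br)(N(C)OC)Cc1c(OCOC)cc(OC)cc1OCOC
F3 | step 3 | rac-1-[4-methoxy-2,6-bis(methoxymethoxy)phenyl]-3-methylbut-3-en-2-ol | C=C(C)C(O)Cc1c(OCOC)cc(OC)cc1OCOC
F4 | step 3 | (1S)-2-[4-methoxy-2,6-bis(methoxymethoxy)phenyl]-1-[(2R)-2-methyloxiran-2-yl]ethan-1-ol | C[C@@]1(CO1)[C@@H](O)Cc1c(OCOC)cc(OC)cc1OCOC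
F5 | step 5 | lithium (2R)-1-{3-[1-(lithiooxy)-1-[methoxy(methyl)amino]ethyl]-4-methoxy-2,6-bis(methoxymethoxy)phenyl}-3-methylbut-3-en-2-olate | C=C(C)[C@H](O[Li])Cc1c(OCOC)cc(OC)c(C(C)(O[Li])N(C)OC)c1OCOC
F6 | step 5 | 1-{3-[(2R)-2-hydroxy-3-methylbut-3-en-1-yl]-6-methoxy-2,4-bis(methoxymethoxy)phenyl}ethan-1-one | C=C(C)[C@H](O)Cc1c(OCOC)cc(OC)c(C(C)=O)c1OCOC
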